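With naphthalene numbering (C1 bears the pendant aryl group), the dihydro ring is closed by a [3+3] union of two complete halves: an itaconate already esterified with both (R)-danshensu units (C2, C3, C4) and a 2-bromobenzhydryl pivalate (C4a, C8a, C1). In one pot a Heck reaction joins C4 to C4a; fluoride then frees the 4'-phenol of the pendant ring, which lies para to C1, so that C1 becomes a p-quinone methide carbon and is attacked by the C2 carbanion. The step exploits this para O/C1 relationship and the C2–H activated by its ester and the C3=C4 styrene unit, and it sets both ring stereocentres; global deprotection follows.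

Key step: step 5

Assumption: the sense of facial induction by the cinchona ion pair at C1 cannot be derived from precedent and the choice between the two pseudo-enantiomeric salts is made so that the (1R) product is favoured.

Abbreviations: PMB = 4-methoxybenzyl, TBS = tert-butyldimethylsilyl, Piv = pivaloyl.

Step 1
Reactants: 1 sodium (R)-danshensu
Product: 2 PMB ester bis-PMB ether of (R)-danshensu with the secondary OH free
Conditions: 4-methoxybenzyl chloride (3.3 equiv), K2CO3, NaI (cat.), DMF, rt
Reagents that add atoms: 4-methoxybenzyl chloride, COc1ccc(CCl)cc1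
Why: Williamson-type O-alkylation under carbonate conditions should take only the carboxylate and the two phenols, leaving the secondary alcohol free and the (R)-centre, which is not involved, unchanged.

Step 2
Reactants: 2 PMB-protected danshensu alcohol (2.1 equiv); 3 itaconyl chloride
Product: 4 itaconate bis-ester carrying both protected (R)-danshensu units
Conditions: pyridine, CH2Cl2, −20 → 0 °C
Reagents that add atoms: none
Why: Acylation of the secondary alcohol by the bis-acid chloride (nucleophilic acyl substitution with pyridine as HCl acceptor) should form both esters with retention at the carbinol centres, the low temperature keeping the exo-methylene group in place.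

Step 3
Reactants: 5 3-(benzyloxy)-4-hydroxybenzaldehyde
Product: 6 3-(benzyloxy)-4-(TBS-oxy)benzaldehyde
Conditions: TBSCl, imidazole, DMF, rt
Reagents that add atoms: tert-butyl(chloro)dimethylsilane, CC(C)(C)[Si](C)(C)Cl
Why: Imidazole-promoted silylation of the one free phenol installs a fluoride-labile mask on the oxygen that later has to become the phenoxide para to C1.

Step 4
Reactants: 7 5-bromo-2,2-dimethyl-1,3-benzodioxole; 6 3-(benzyloxy)-4-(TBS-oxy)benzaldehyde
Product: 10 racemic 2-bromobenzhydryl pivalate, via aryllithium 8 (not isolated), via lithium alkoxide 9 (not isolated)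
Conditions: LiN(i-Pr)2, THF, −78 °C; then 6, −78 °C; then pivaloyl chloride, −78 → 0 °C
Reagents that add atoms: pivaloyl chloride, CC(C)(C)C(Cl)=O
Why: Directed ortho-lithiation by the amide base should remove the proton flanked by ring oxygen and bromine without halogen–metal exchange, 1,2-addition to the aldehyde gives the alkoxide and in situ O-acylation the pivalate; the carbinol centre forms racemic, which is acceptable because it becomes the planar methide carbon in step 5.

Step 5
Reactants: 10 racemic 2-bromobenzhydryl pivalate; 4 itaconate bis-ester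
Product: 13 protected trans-(1R,2S)-dihydronaphthalene bis-ester, via Heck adduct 11 (not isolated), via p-quinone methide 12 (not isolated)
Conditions: Pd2(dba)3 (2.5 mol %), [HP(t-Bu)3]BF4 (10 mol %), Cy2NMe (1.5 equiv), toluene, 75 °C; then same flask, CsF (3 equiv), N-(9-anthracenylmethyl)cinchoninium or -cinchonidinium chloride (10 mol %, pseudo-enantiomer chosen for 13), −20 → 0 °C; aq NH4Cl
Reagents that add atoms: none
Why: Proposed new method: a one-pot Mizoroki–Heck/p-quinone-methide annulation, closest in type to domino Heck/intramolecular condensation annulations of ortho-functionalised aryl halides with itaconates and to 1,6-conjugate-addition annulations of aryl p-quinone methides that carry an ortho-tethered carbon nucleophile. Oxidative addition of zerovalent palladium into the C–Br bond of 10, insertion of the itaconate CH2= terminus and β-hydride elimination should give the (E)-arylidenesuccinate 11 (aryl C4a–C4 bond); fluoride then removes the para silyl group, the phenoxide expels pivalate to give the p-quinone methide 12, and the ammonium dienolate formed at the allylic α-CH2 of the succinate adds to the methide carbon (C1–C2 bond). The six-membered ring closes by a 6-exo-trig conjugate addition; α-attack is the only option because γ-attack would need a four-membered ring, and the (E)-geometry from the Heck stage places the CH2 group cis to the aryl ring as the closure requires. C1 is created at the planar methide carbon (both enantiomers of 10 converge on 12) and its face is selected by the chiral cinchona ion pair, the two (R)-ester units making the minor C1 epimer a separable diastereomer. C2 is set trans to the C1 aryl group, kinetically through the less crowded approach and thermodynamically because its α-proton remains exchangeable under the basic conditions. The step needs the arylation to be complete before the quinone methide is released, which is secured by keeping the 4'-phenol silylated until fluoride is added.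

Step 6
Reactants: 13 protected trans-(1R,2S)-dihydronaphthalene bis-ester
Product: 14 CNP0244800.2
Conditions: BCl3 (excess), pentamethylbenzene (excess), CH2Cl2, −78 → −20 °C; MeOH, then water
Reagents that add atoms: none
Why: Lewis-acid cleavage of benzylic C–O bonds with Friedel–Crafts transfer of the benzyl cations to the non-basic scavenger pentamethylbenzene should remove the four PMB ethers, two PMB esters, the benzyl ether and the isopropylidene ketal at low temperature, while the secondary alkyl esters, the C3=C4 double bond and all four stereocentres are not touched.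

Compound list
1 | sodium (2R)-3-(3,4-dihydroxyphenyl)-2-hydroxypropanoate (sodium danshensu) | O[C@H](Cc1ccc(O)c(O)c1)C(=O)[O-].[Na+] | starting material
2 | 4-methoxybenzyl (2R)-3-{3,4-bis[(4-methoxybenzyl)oxy]phenyl}-2-hydroxypropanoate | O[C@H](Cc1ccc(OCc2ccc(OC)cc2)c(OCc2ccc(OC)cc2)c1)C(=O)OCc1ccc(OC)cc1 | intermediate
3 | itaconyl chloride (2-methylidenebutanedioyl dichloride) | C=C(CC(Cl)=O)C(Cl)=O | starting material
4 | bis[(2R)-3-{3,4-bis[(4-methoxybenzyl)oxy]phenyl}-1-[(4-methoxybenzyl)oxy]-1-oxopropan-2-yl] 2-methylidenebutanedioate | C=C(CC(=O)O[C@H](Cc1ccc(OCc2ccc(OC)cc2)c(OCc2ccc(OC)cc2)c1)C(=O)OCc1ccc(OC)cc1)C(=O)O[C@H](Cc1ccc(OCc2ccc(OC)cc2)c(OCc2ccc(OC)cc2)c1)C(=O)OCc1ccc(OC)cc1 | intermediate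
5 | 3-(benzyloxy)-4-hydroxybenzaldehyde | O=Cc1ccc(O)c(OCc2ccccc2)c1 | starting material
6 | 3-(benzyloxy)-4-[(tert-butyldimethylsilyl)oxy]benzaldehyde | O=Cc1ccc(O[Si](C)(C)C(C)(C)C)c(OCc2ccccc2)c1 | intermediate
7 | 5-bromo-2,2-dimethyl-1,3-benzodioxole | CC1(C)Oc2ccc(Br)cc2O1 | starting material
8 | (5-bromo-2,2-dimethyl-1,3-benzodioxol-4-yl)lithium (not isolated) | [Li]c1c(Br)ccc2OC(C)(C)Oc12 | intermediate
9 | lithium [3-(benzyloxy)-4-(TBS-oxy)phenyl](5-bromo-2,2-dimethyl-1,3-benzodioxol-4-yl)methanolate, racemic (not isolated) | [Li]OC(c1ccc(O[Si](C)(C)C(C)(C)C)c(OCc2ccccc2)c1)c1c(Br)ccc2OC(C)(C)Oc12 | intermediate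
10 | [3-(benzyloxy)-4-(TBS-oxy)phenyl](5-bromo-2,2-dimethyl-1,3-benzodioxol-4-yl)methyl 2,2-dimethylpropanoate, racemic | CC(C)(C)C(=O)OC(c1ccc(O[Si](C)(C)C(C)(C)C)c(OCc2ccccc2)c1)c1c(Br)ccc2OC(C)(C)Oc12 | intermediate
11 | bis(protected (R)-danshensu) ester of (E)-2-[(4-{[3-(benzyloxy)-4-(TBS-oxy)phenyl](pivaloyloxy)methyl}-2,2-dimethyl-1,3-benzodioxol-5-yl)methylidene]butanedioic acid, both carbinol epimers (not isolated) | CC(C)(C)C(=O)OC(c1ccc(O[Si](C)(C)C(C)(C)C)c(OCc2ccccc2)c1)c1c(/C=C(/C(=O)O[C@H](Cc2ccc(OCc3ccc(OC)cc3)c(OCc3ccc(OC)cc3)c2)C(=O)OCc2ccc(OC)cc2)CC(=O)O[C@H](Cc2ccc(OCc3ccc(OC)cc3)c(OCc3ccc(OC)cc3)c2)C(=O)OCc2ccc(OC)cc2)ccc2OC(C)(C)Oc12 | intermediate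
12 | p-quinone methide from 11: the 3-(benzyloxy)-4-oxocyclohexa-2,5-dien-1-ylidene unit is attached through the methide CH to C4 of the benzodioxole that carries the (E)-arylidenesuccinate bis-ester at C5 (not isolated) | O=C1C=CC(=Cc2c(/C=C(/C(=O)O[C@H](Cc3ccc(OCc4ccc(OC)cc4)c(OCc4ccc(OC)cc4)c3)C(=O)OCc3ccc(OC)cc3)CC(=O)O[C@H](Cc3ccc(OCc4ccc(OC)cc4)c(OCc4ccc(OC)cc4)c3)C(=O)OCc3ccc(OC)cc3)ccc3OC(C)(C)Oc23)C=C1OCc1ccccc1 | intermediate
13 | bis[(2R)-3-{3,4-bis[(4-methoxybenzyl)oxy]phenyl}-1-[(4-methoxybenzyl)oxy]-1-oxopropan-2-yl] (1R,2S)-1-[3-(benzyloxy)-4-hydroxyphenyl]-7,8-(isopropylidenedioxy)-1,2-dihydronaphthalene-2,3-dicarboxylate (1-aryl and 2-ester trans) | O=C(O[C@H](Cc1ccc(OCc2ccc(OC)cc2)c(OCc2ccc(OC)cc2)c1)C(=O)OCc1ccc(OC)cc1)C1=Cc2ccc3OC(C)(C)Oc3c2[C@@H](c2ccc(O)c(OCc3ccccc3)c2)[C@@H]1C(=O)O[C@H](Cc1ccc(OCc2ccc(OC)cc2)c(OCc2ccc(OC)cc2)c1)C(=O)OCc1ccc(OC)cc1 | intermediate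
14 | CNP0244800.2: bis[(1R)-1-carboxy-2-(3,4-dihydroxyphenyl)ethyl] (1R,2S)-1-(3,4-dihydroxyphenyl)-7,8-dihydroxy-1,2-dihydronaphthalene-2,3-dicarboxylate | O=C(O[C@H](Cc1ccc(O)c(O)c1)C(=O)O)C1=Cc2ccc(O)c(O)c2[C@@H](c2ccc(O)c(O)c2)[C@@H]1C(=O)O[C@H](Cc1ccc(O)c(O)c1)C(=O)O | target

Total step count: 6. Longest linear sequence: 4 steps (steps 1, 2, 5, 6, or equally steps 3, 4, 5, 6).

Steps most likely to fail

1. Step 5 (proposed new method). What may go wrong:
- oligomerisation of the quinone methide through intermolecular phenoxide attack;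
- poor facial selectivity at C1;
- competing palladium-mediated C–H arylation of the pendant ring;
- base-induced migration of the C3=C4 double bond or air oxidation to the arylnaphthalene.

Fallback: the two bond formations are separated and the stereochemistry is secured by separation instead of catalyst control. It sets out from 10 and 4. The Heck coupling is run alone under the same palladium conditions and the (E)-arylidenesuccinate 11 is isolated. Bu4NF with Cs2CO3 in THF at 0 °C then triggers desilylation, loss of pivalate and the intramolecular 1,6-addition without a chiral additive. This should give 13 together with its (1S,2R) diastereomer F1. Both carry the two (R)-ester units, so they are diastereomers and would be separated by preparative HPLC. The route is rejoined at 13.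

2. Step 6. What may go wrong:
- incomplete cleavage at one of the eight protected sites;
- Friedel–Crafts re-benzylation of the liberated catechol rings;
- acid-induced epimerisation at C2.

Fallback: a two-stage orthogonal deprotection that sets out from 13. Protic acidolysis with TFA/anisole/water (0 °C → rt) first removes the six PMB groups and the isopropylidene ketal, giving the 3'-O-benzyl ether of the target F2. The single remaining aryl benzyl ether is then cleaved with BCl3/pentamethylbenzene at −78 °C. The route comes back at 14.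

3. Step 2. What may go wrong:
- base-induced isomerisation of the exo-methylene unit to the mesaconate or citraconate (through a ketene or dienolate);
- incomplete second acylation.

Fallback: a stepwise esterification that sets out from 2. Itaconic anhydride is opened by one equivalent of 2 (toluene, 60 °C, no base) at its non-conjugated carbonyl, giving the itaconic acid 4-monoester F3. Carbodiimide coupling of the remaining conjugated acid with a second equivalent of 2 (EDC·HCl, catalytic DMAP, CH2Cl2, 0 °C) then gives the bis-ester. The route comes back at 4.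

Further compounds
F1 | step 5 | (1S,2R) diastereomer of 13 (same protected bis-ester, both ring centres inverted) | O=C(O[C@H](Cc1ccc(OCc2ccc(OC)cc2)c(OCc2ccc(OC)cc2)c1)C(=O)OCc1ccc(OC)cc1)C1=Cc2ccc3OC(C)(C)Oc3c2[C@H](c2ccc(O)c(OCc3ccccc3)c2)[C@H]1C(=O)O[C@H](Cc1ccc(OCc2ccc(OC)cc2)c(OCc2ccc(OC)cc2)c1)C(=O)OCc1ccc(OC)cc1
F2 | step 6 | bis[(1R)-1-carboxy-2-(3,4-dihydroxyphenyl)ethyl] (1R,2S)-1-[3-(benzyloxy)-4-hydroxyphenyl]-7,8-dihydroxy-1,2-dihydronaphthalene-2,3-dicarboxylate | O=C(O[C@H](Cc1ccc(O)c(O)c1)C(=O)O)C1=Cc2ccc(O)c(O)c2[C@@H](c2ccc(O)c(OCc3ccccc3)c2)[C@@H]1C(=O)O[C@H](Cc1ccc(O)c(O)c1)C(=O)O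
F3 | step 2 | 4-[(2R)-3-{3,4-bis[(4-methoxybenzyl)oxy]phenyl}-1-[(4-methoxybenzyl)oxy]-1-oxopropan-2-yl] hydrogen 2-methylidenebutanedioate (itaconic acid 4-monoester) | C=C(CC(=O)O[C@H](Cc1ccc(OCc2ccc(OC)cc2)c(OCc2ccc(OC)cc2)c1)C(=O)OCc1ccc(OC)cc1)C(=O)O
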